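## Retrosynthetic overview

1. Target ⇐ removal of two silyl ethers. The C6 ester stereocentre is set last, by protonation of the C1–C6 enolate on the face opposite the isopropyl and angelate groups.
2. C6 ester ⇐ enolate hydroxylation and esterification with a silyl-protected (E)-4-hydroxy-2-methylbut-2-enoic acid. C4 angelate ⇐ Mitsunobu inversion of a trans-4-hydroxy enone. Isopropyl ⇐ isopropenyl.
3. The only ring (the p-menthane six-membered ring) ⇐ head-to-tail C–C closure of an acyclic oxidised neral, (2Z)-3-(silyloxymethyl)-7-methyl-4-oxoocta-2,6-dienal, by a catalytic asymmetric carbonyl-ene (Prins-type) cyclization. This is the laboratory counterpart of the cyclase step that closes a neryl cation onto its distal prenyl alkene.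
4. That aldehyde ⇐ singlet-oxygen opening of a 2-prenyl-3-(silyloxymethyl)furan ⇐ furan-3-ylmethanol + prenyl bromide.

Assumption: the SMILES is read as drawn, i.e. the (4S,5S,6S) all-cis isomer. Cyclohex-2-en-1-one numbering is used throughout: C1 = C=O, C2 = C(CH2OH), C3 = CH, C4 = CH–O-angelate (Z ester), C5 = CH–isopropyl, C6 = CH–O-(E)-4-hydroxy-2-methylbut-2-enoate.

## Route

Step 1
Reactants: 1 furan-3-ylmethanol; 2 1-bromo-3-methylbut-2-ene (prenyl bromide)
Product: 5 tert-butyldimethyl{[2-(3-methylbut-2-en-1-yl)furan-3-yl]methoxy}silane, via dilithiated furanmethanol 3 (not isolated), via lithium alkoxide 4 (not isolated)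
Conditions: n-BuLi (2.05 equiv), THF, –78 → 0 °C; 2 (1.0 equiv), –78 → 0 °C; then TBSCl (1.3 equiv), DMAP (0.1 equiv), 0 °C → rt
Reagents that add atoms: tert-butyl(chloro)dimethylsilane (TBSCl), CC(C)(C)[Si](C)(C)Cl
Why: Directed ortho-lithiation (the lithium alkoxide steers the second n-BuLi to C2 of the furan), SN2 alkylation of the C2 aryllithium at the primary carbon of prenyl bromide, and O-silylation of the remaining alkoxide in the same flask; no stereocentre is formed.

Step 2
Reactants: 5 tert-butyldimethyl{[2-(3-methylbut-2-en-1-yl)furan-3-yl]methoxy}silane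
Product: 7 (2Z)-3-{[(tert-butyldimethylsilyl)oxy]methyl}-7-methyl-4-oxoocta-2,6-dienal, via furan endoperoxide 6 (not isolated)
Conditions: O2, hν (visible), tetraphenylporphyrin (0.5 mol %), CH2Cl2, –78 °C; then Me2S (3 equiv), –78 → 0 °C; used crude
Reagents that add atoms: dioxygen, O=O
Why: Singlet-oxygen [4+2] cycloaddition to the electron-rich furan is about two orders of magnitude faster than the ene reaction of the trisubstituted prenyl alkene, and Me2S reduction of the O–O bond unveils the cis-enedione, so the Z geometry needed for ring closure is inherited from the furan ring.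

Step 3
Reactants: 7 (2Z)-3-{[(tert-butyldimethylsilyl)oxy]methyl}-7-methyl-4-oxoocta-2,6-dienal
Product: 8 (4R,5S)-2-{[(tert-butyldimethylsilyl)oxy]methyl}-4-hydroxy-5-(prop-1-en-2-yl)cyclohex-2-en-1-one (4,5-trans)
Conditions: confined chiral imidodiphosphorimidate Brønsted acid (IDPi, 3,3'-aryl BINOL units, N-perfluoroarylsulfonyl groups; enantiomer chosen to give (4R,5S); 2 mol %), CHCl3, 4 Å MS, –40 °C
Reagents that add atoms: none
Why: Proposed new method: the acid-activated aldehyde is attacked by the CH terminus of the prenyl alkene in a 6-exo chair-like array with concerted transfer of an allylic methyl hydrogen to oxygen (intramolecular carbonyl-ene, the Prins-type counterpart of the cyclase-mediated closure of a neryl cation to the p-menthane ring), which forms the only ring with OH and isopropenyl trans (both pseudo-equatorial) while the confined chiral anion selects the aldehyde face and so fixes C5 as S and C4 as R; the closest known reaction type is the imidodiphosphorimidate-catalysed asymmetric cyclization of neral to (1R,6S)-trans-isopiperitenol, and the extra 4-oxo group should make the aldehyde more electrophilic and the product alcohol less prone to ionise.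

Step 4
Reactants: 8 (4R,5S)-2-{[(tert-butyldimethylsilyl)oxy]methyl}-4-hydroxy-5-(prop-1-en-2-yl)cyclohex-2-en-1-one; 9 angelic acid, (2Z)-2-methylbut-2-enoic acid
Product: 10 (4S,5S)-2-{[(tert-butyldimethylsilyl)oxy]methyl}-4-{[(2Z)-2-methylbut-2-enoyl]oxy}-5-(prop-1-en-2-yl)cyclohex-2-en-1-one (4,5-cis)
Conditions: 9 (1.5 equiv), PPh3 (1.6 equiv), DIAD (1.6 equiv), toluene, 0 °C → rt
Reagents that add atoms: none
Why: Mitsunobu esterification: the angelate carboxylate displaces the alkoxyphosphonium by SN2 with inversion at C4 (R to S, now cis to C5), and because the acid reacts as a nucleophile and is never acyl-activated its Z geometry is not at risk, while E2 loss toward C5 is disfavoured because H-5 is syn to the leaving group.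

Step 5
Reactants: 10 (4S,5S)-2-{[(tert-butyldimethylsilyl)oxy]methyl}-4-{[(2Z)-2-methylbut-2-enoyl]oxy}-5-(prop-1-en-2-yl)cyclohex-2-en-1-one
Product: 11 (4R,5S)-2-{[(tert-butyldimethylsilyl)oxy]methyl}-4-{[(2Z)-2-methylbut-2-enoyl]oxy}-5-(propan-2-yl)cyclohex-2-en-1-one (4,5-cis)
Conditions: H2 (1 atm), RhCl(PPh3)3 (5 mol %), benzene, rt
Reagents that add atoms: none
Why: Homogeneous hydrogenation with Wilkinson's catalyst reduces only the 1,1-disubstituted isopropenyl alkene and leaves the trisubstituted enone and angelate alkenes (as in the known carvone to carvotanacetone reduction); no stereocentre is formed, and the C4 descriptor changes from S to R only because the CIP ranking of C3 and C5 reverses.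

Step 6
Reactants: 11 (4R,5S)-2-{[(tert-butyldimethylsilyl)oxy]methyl}-4-{[(2Z)-2-methylbut-2-enoyl]oxy}-5-(propan-2-yl)cyclohex-2-en-1-one
Product: 13 (4S,5R,6R)-2-{[(tert-butyldimethylsilyl)oxy]methyl}-6-hydroxy-4-{[(2Z)-2-methylbut-2-enoyl]oxy}-5-(propan-2-yl)cyclohex-2-en-1-one (6-OH trans to isopropyl), via sodium enolate 12 (not isolated)
Conditions: NaN(SiMe3)2 (1.1 equiv), THF, –78 °C; then 2-(phenylsulfonyl)-3-phenyloxaziridine (1.3 equiv), –78 °C; AcOH quench
Reagents that add atoms: 2-(phenylsulfonyl)-3-phenyloxaziridine (Davis oxaziridine, racemic), O=S(=O)(c1ccccc1)N1OC1c1ccccc1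
Why: Kinetic deprotonation at the only α' position (C6) gives the cross-conjugated enolate, which is hydroxylated (Davis enolate oxidation) on the face opposite the cis isopropyl and angelate groups, so the new hydroxyl is trans to isopropyl (6R); this centre is reset in step 10, and the C5 descriptor becomes R only through a CIP ranking change.

Step 7
Reactants: 14 [(tert-butyldimethylsilyl)oxy]acetaldehyde; 15 ethyl 2-(triphenylphosphoranylidene)propanoate
Product: 16 ethyl (2E)-4-[(tert-butyldimethylsilyl)oxy]-2-methylbut-2-enoate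
Conditions: CH2Cl2, rt
Reagents that add atoms: none
Why: Wittig olefination with an α-methyl stabilised ylide gives the trisubstituted enoate with high E selectivity (thermodynamically controlled oxaphosphetane formation).

Step 8
Reactants: 16 ethyl (2E)-4-[(tert-butyldimethylsilyl)oxy]-2-methylbut-2-enoate
Product: 17 (2E)-4-[(tert-butyldimethylsilyl)oxy]-2-methylbut-2-enoic acid
Conditions: LiOH·H2O (3 equiv), THF/MeOH/H2O, rt; then 1 M HCl to pH 4, 0 °C
Reagents that add atoms: lithium hydroxide, [Li+].[OH-]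
Why: Ester saponification (acyl–oxygen cleavage by hydroxide) leaves the primary TBS ether and the E alkene untouched.

Step 9
Reactants: 13 (4S,5R,6R)-2-{[(tert-butyldimethylsilyl)oxy]methyl}-6-hydroxy-4-{[(2Z)-2-methylbut-2-enoyl]oxy}-5-(propan-2-yl)cyclohex-2-en-1-one; 17 (2E)-4-[(tert-butyldimethylsilyl)oxy]-2-methylbut-2-enoic acid
Product: 18 (4S,5S,6R)-6-{[(2E)-4-[(tert-butyldimethylsilyl)oxy]-2-methylbut-2-enoyl]oxy}-2-{[(tert-butyldimethylsilyl)oxy]methyl}-4-{[(2Z)-2-methylbut-2-enoyl]oxy}-5-(propan-2-yl)cyclohex-2-en-1-one (6-epimer of the protected target)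
Conditions: DCC (1.5 equiv), DMAP (0.2 equiv), CH2Cl2, 0 °C → rt
Reagents that add atoms: none
Why: Steglich esterification (carbodiimide activation, DMAP acyl transfer) acylates the secondary α-hydroxy ketone with retention at C6; the E acid cannot isomerise further and the angelate already in place is not activated.

Step 10
Reactants: 18 (4S,5S,6R)-6-{[(2E)-4-[(tert-butyldimethylsilyl)oxy]-2-methylbut-2-enoyl]oxy}-2-{[(tert-butyldimethylsilyl)oxy]methyl}-4-{[(2Z)-2-methylbut-2-enoyl]oxy}-5-(propan-2-yl)cyclohex-2-en-1-one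
Product: 20 (4S,5S,6S)-6-{[(2E)-4-[(tert-butyldimethylsilyl)oxy]-2-methylbut-2-enoyl]oxy}-2-{[(tert-butyldimethylsilyl)oxy]methyl}-4-{[(2Z)-2-methylbut-2-enoyl]oxy}-5-(propan-2-yl)cyclohex-2-en-1-one (all-cis), via lithium enolate 19 (not isolated)
Conditions: LiN(SiMe3)2 (1.1 equiv), THF, –78 °C, 20 min; then cannulated into AcOH (5 equiv), THF, –78 °C
Reagents that add atoms: none
Why: Deprotonation at C6 (the most acidic C–H, α to the ketone and bearing the acyloxy group) gives an enolate in which A(1,2) strain with the C6 acyloxy group puts the C5 isopropyl pseudo-axial, so kinetic enolate protonation occurs axially on the face opposite both isopropyl and angelate and leaves the C6 ester cis to isopropyl (6S, the contra-steric all-cis epimer).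

Step 11
Reactants: 20 (4S,5S,6S)-6-{[(2E)-4-[(tert-butyldimethylsilyl)oxy]-2-methylbut-2-enoyl]oxy}-2-{[(tert-butyldimethylsilyl)oxy]methyl}-4-{[(2Z)-2-methylbut-2-enoyl]oxy}-5-(propan-2-yl)cyclohex-2-en-1-one
Product: 21 (4S,5S,6S)-6-{[(2E)-4-hydroxy-2-methylbut-2-enoyl]oxy}-2-(hydroxymethyl)-4-{[(2Z)-2-methylbut-2-enoyl]oxy}-5-(propan-2-yl)cyclohex-2-en-1-one (CNP0281432.2)
Conditions: HF·pyridine, pyridine/THF, 0 °C → rt
Reagents that add atoms: none
Why: Fluoride-mediated desilylation under buffered acidic conditions cleaves both primary allylic TBS ethers without touching the two unsaturated esters, the enone or the epimerisable C6 centre.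

## Compound list

1 | furan-3-ylmethanol | OCc1ccoc1 | starting material
2 | 1-bromo-3-methylbut-2-ene (prenyl bromide) | CC(C)=CCBr | starting material
3 | lithium (2-lithiofuran-3-yl)methanolate (C2,O-dilithiated furanmethanol) | [Li]c1occc1CO[Li] | intermediate
4 | lithium [2-(3-methylbut-2-en-1-yl)furan-3-yl]methanolate | CC(C)=CCc1occc1C[O-].[Li+] | intermediate
5 | tert-butyldimethyl{[2-(3-methylbut-2-en-1-yl)furan-3-yl]methoxy}silane | CC(C)=CCc1occc1CO[Si](C)(C)C(C)(C)C | intermediate
6 | 6-{[(tert-butyldimethylsilyl)oxy]methyl}-1-(3-methylbut-2-en-1-yl)-2,3,7-trioxabicyclo[2.2.1]hept-5-ene (racemic furan endoperoxide) | CC(C)=CCC12OOC(O1)C=C2CO[Si](C)(C)C(C)(C)C | intermediate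
7 | (2Z)-3-{[(tert-butyldimethylsilyl)oxy]methyl}-7-methyl-4-oxoocta-2,6-dienal | O=C/C=C(CO[Si](C)(C)C(C)(C)C)\C(=O)CC=C(C)C | intermediate
8 | (4R,5S)-2-{[(tert-butyldimethylsilyl)oxy]methyl}-4-hydroxy-5-(prop-1-en-2-yl)cyclohex-2-en-1-one | O[C@@H]1C=C(CO[Si](C)(C)C(C)(C)C)C(=O)C[C@H]1C(C)=C | intermediate
9 | angelic acid, (2Z)-2-methylbut-2-enoic acid | C/C=C(/C)C(=O)O | starting material
10 | (4S,5S)-2-{[(tert-butyldimethylsilyl)oxy]methyl}-4-{[(2Z)-2-methylbut-2-enoyl]oxy}-5-(prop-1-en-2-yl)cyclohex-2-en-1-one | C/C=C(/C)C(=O)O[C@H]1C=C(CO[Si](C)(C)C(C)(C)C)C(=O)C[C@H]1C(C)=C | intermediate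
11 | (4R,5S)-2-{[(tert-butyldimethylsilyl)oxy]methyl}-4-{[(2Z)-2-methylbut-2-enoyl]oxy}-5-(propan-2-yl)cyclohex-2-en-1-one | C/C=C(/C)C(=O)O[C@H]1C=C(CO[Si](C)(C)C(C)(C)C)C(=O)C[C@H]1C(C)C | intermediate
12 | sodium C1–C6 enolate of 11 | C/C=C(/C)C(=O)O[C@H]1C=C(CO[Si](C)(C)C(C)(C)C)C([O-])=C[C@H]1C(C)C.[Na+] | intermediate
13 | (4S,5R,6R)-2-{[(tert-butyldimethylsilyl)oxy]methyl}-6-hydroxy-4-{[(2Z)-2-methylbut-2-enoyl]oxy}-5-(propan-2-yl)cyclohex-2-en-1-one | C/C=C(/C)C(=O)O[C@H]1C=C(CO[Si](C)(C)C(C)(C)C)C(=O)[C@H](O)[C@H]1C(C)C | intermediate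
14 | [(tert-butyldimethylsilyl)oxy]acetaldehyde | O=CCO[Si](C)(C)C(C)(C)C | starting material
15 | ethyl 2-(triphenylphosphoranylidene)propanoate | CCOC(=O)C(C)=P(c1ccccc1)(c1ccccc1)c1ccccc1 | starting material
16 | ethyl (2E)-4-[(tert-butyldimethylsilyl)oxy]-2-methylbut-2-enoate | CCOC(=O)/C(C)=C/CO[Si](C)(C)C(C)(C)C | intermediate
17 | (2E)-4-[(tert-butyldimethylsilyl)oxy]-2-methylbut-2-enoic acid | OC(=O)/C(C)=C/CO[Si](C)(C)C(C)(C)C | intermediate
18 | (4S,5S,6R)-6-{[(2E)-4-[(tert-butyldimethylsilyl)oxy]-2-methylbut-2-enoyl]oxy}-2-{[(tert-butyldimethylsilyl)oxy]methyl}-4-{[(2Z)-2-methylbut-2-enoyl]oxy}-5-(propan-2-yl)cyclohex-2-en-1-one | C/C=C(/C)C(=O)O[C@H]1C=C(CO[Si](C)(C)C(C)(C)C)C(=O)[C@H](OC(=O)/C(C)=C/CO[Si](C)(C)C(C)(C)C)[C@H]1C(C)C | intermediate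
19 | lithium C1–C6 enolate of 18 | C/C=C(/C)C(=O)O[C@H]1C=C(CO[Si](C)(C)C(C)(C)C)C([O-])=C(OC(=O)/C(C)=C/CO[Si](C)(C)C(C)(C)C)[C@H]1C(C)C.[Li+] | intermediate
20 | (4S,5S,6S)-6-{[(2E)-4-[(tert-butyldimethylsilyl)oxy]-2-methylbut-2-enoyl]oxy}-2-{[(tert-butyldimethylsilyl)oxy]methyl}-4-{[(2Z)-2-methylbut-2-enoyl]oxy}-5-(propan-2-yl)cyclohex-2-en-1-one | C/C=C(/C)C(=O)O[C@H]1C=C(CO[Si](C)(C)C(C)(C)C)C(=O)[C@@H](OC(=O)/C(C)=C/CO[Si](C)(C)C(C)(C)C)[C@H]1C(C)C | intermediate
21 | (4S,5S,6S)-6-{[(2E)-4-hydroxy-2-methylbut-2-enoyl]oxy}-2-(hydroxymethyl)-4-{[(2Z)-2-methylbut-2-enoyl]oxy}-5-(propan-2-yl)cyclohex-2-en-1-one | C/C=C(/C)C(=O)O[C@H]1C=C(CO)C(=O)[C@@H](OC(=O)/C(C)=C/CO)[C@H]1C(C)C | target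

## Step count and risks

Total steps: 11. Longest linear sequence: 9 (steps 1–6, 9, 10, 11); steps 7 and 8 make the side-chain acid.

The three steps most likely to fail:

Step 3 (asymmetric ring closure). The substrate class is new for this catalyst type. The cis-enedione can isomerise to E, deconjugate, or undergo an acid-mediated aldol to a hydroxycyclopentenone, and the catalyst pocket may not accept the silyloxymethyl group. Fallback: setting out from 7, a stoichiometric achiral Lewis acid (Me2AlCl, CH2Cl2, –78 °C) effects the same carbonyl-ene closure to give the racemic trans-hydroxy enone rac-(4R*,5S*)-2-{[(tert-butyldimethylsilyl)oxy]methyl}-4-hydroxy-5-(prop-1-en-2-yl)cyclohex-2-en-1-one F1. Lipase-catalysed acylation (Burkholderia cepacia lipase, vinyl acetate, MTBE, 30 °C) then resolves it. Kazlauskas' rule predicts that the (4R,5S) enantiomer is acetylated (to be confirmed by Mosher analysis), giving (4R,5S)-4-acetoxy-2-{[(tert-butyldimethylsilyl)oxy]methyl}-5-(prop-1-en-2-yl)cyclohex-2-en-1-one F2, which is separated from the unreacted antipode. Methanolysis (K2CO3, MeOH, 0 °C) returns to the route at 8.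

Step 4 (Mitsunobu with angelic acid). The alcohol is hindered and angelic acid is only moderately acidic, so retention by acyl transfer, elimination toward a phenol, or low conversion are possible. Fallback: setting out from 8, inversion is separated from angeloylation. Mitsunobu reaction with the more acidic 4-nitrobenzoic acid (PPh3, DIAD, toluene) gives the (4S,5S)-4-nitrobenzoate, (4S,5S)-2-{[(tert-butyldimethylsilyl)oxy]methyl}-4-[(4-nitrobenzoyl)oxy]-5-(prop-1-en-2-yl)cyclohex-2-en-1-one F3. Methanolysis (K2CO3, MeOH, 0 °C) gives the cis alcohol (4S,5S)-2-{[(tert-butyldimethylsilyl)oxy]methyl}-4-hydroxy-5-(prop-1-en-2-yl)cyclohex-2-en-1-one F4. Acylation with retention, using the mixed anhydride of 9 with 2,4,6-trichlorobenzoyl chloride (Et3N, toluene, 80 °C, no DMAP, to avoid Z to E isomerisation), returns to the route at 10.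

Step 10 (kinetic protonation). H-6 of 18 lies on the hindered face, so deprotonation may be slow. The free enolate could also undergo acyl migration (Chan-type rearrangement), and reversible protonation would drift toward the trans epimer. Fallback: setting out from 18, the enol is made without a free enolate. Soft enolisation (Me3SiOSO2CF3, Et3N, CH2Cl2, –78 → 0 °C) gives the trimethylsilyl enol ether (4S,5S)-6-{[(2E)-4-[(tert-butyldimethylsilyl)oxy]-2-methylbut-2-enoyl]oxy}-2-{[(tert-butyldimethylsilyl)oxy]methyl}-4-{[(2Z)-2-methylbut-2-enoyl]oxy}-5-(propan-2-yl)-1-[(trimethylsilyl)oxy]cyclohexa-1(6),2-diene F5. HF·pyridine (THF/pyridine, –20 → 0 °C) then protonates C6 of the enol ether on the open face and removes both TBS groups in the same operation, returning to the route at the target 21 and bypassing 20. The regiochemistry of the soft enolisation (C6 versus the γ position C4) must be checked.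

## Further compounds

F1 | step 3 | rac-(4R*,5S*)-2-{[(tert-butyldimethylsilyl)oxy]methyl}-4-hydroxy-5-(prop-1-en-2-yl)cyclohex-2-en-1-one (racemate, both enantiomers written) | O[C@@H]1C=C(CO[Si](C)(C)C(C)(C)C)C(=O)C[C@H]1C(C)=C.O[C@H]1C=C(CO[Si](C)(C)C(C)(C)C)C(=O)C[C@@H]1C(C)=C
F2 | step 3 | (4R,5S)-4-acetoxy-2-{[(tert-butyldimethylsilyl)oxy]methyl}-5-(prop-1-en-2-yl)cyclohex-2-en-1-one | CC(=O)O[C@@H]1C=C(CO[Si](C)(C)C(C)(C)C)C(=O)C[C@H]1C(C)=C
F3 | step 4 | (4S,5S)-2-{[(tert-butyldimethylsilyl)oxy]methyl}-4-[(4-nitrobenzoyl)oxy]-5-(prop-1-en-2-yl)cyclohex-2-en-1-one | O=C(O[C@H]1C=C(CO[Si](C)(C)C(C)(C)C)C(=O)C[C@H]1C(C)=C)c1ccc(cc1)[N+](=O)[O-]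
F4 | step 4 | (4S,5S)-2-{[(tert-butyldimethylsilyl)oxy]methyl}-4-hydroxy-5-(prop-1-en-2-yl)cyclohex-2-en-1-one | O[C@H]1C=C(CO[Si](C)(C)C(C)(C)C)C(=O)C[C@H]1C(C)=C
F5 | step 10 | (4S,5S)-6-{[(2E)-4-[(tert-butyldimethylsilyl)oxy]-2-methylbut-2-enoyl]oxy}-2-{[(tert-butyldimethylsilyl)oxy]methyl}-4-{[(2Z)-2-methylbut-2-enoyl]oxy}-5-(propan-2-yl)-1-[(trimethylsilyl)oxy]cyclohexa-1(6),2-diene | C/C=C(/C)C(=O)O[C@H]1C=C(CO[Si](C)(C)C(C)(C)C)C(O[Si](C)(C)C)=C(OC(=O)/C(C)=C/CO[Si](C)(C)C(C)(C)C)[C@H]1C(C)C
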